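A direct plan would follow the biosynthesis: methyl 4-hydroxycinnamate would be O-geranylated to ester A1.
A1 would acylate the dianion of 4-hydroxy-6-methyl-2-pyrone to give pyrone ketone A2, and Mg(OCH3)2 would refold A2 by a Claisen condensation into chalcone A3.
Chalcone isomerase would then close ring C to the flavanone.
Its weakest steps would be:
(a) the dianion acylation, which would need excess pyrone and amide base and would leave 1,2- against 1,4-attack on the enoate to temperature control;
(b) the ring opening and Claisen aromatisation, which would spend two steps and hot methoxide on late material to rebuild a phloroglucinol ring that can be bought, with Claisen against aldol folding left to a chelate;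
(c) the enzymatic oxa-Michael closure, which would set the only stereocentre last by a ring closure that also runs uncatalysed to racemate, on a non-natural 4-O-alkylated substrate.

**Plan of the new route**
The retrosynthesis removes the two silyl groups, then cuts the C2–C1' bond between ring C and ring B, and last the C–B bond and the geranyl O–CH2 bond of the aryl donor.
This leaves 5,7-dihydroxychromone (rings A and C, bought) and 4-bromophenol plus geranyl bromide (ring B); ring B is joined last and no ring is closed anywhere.
Enabling feature: C2 is the β-carbon of the O1–C2=C3–C4=O vinylogous ester of ring C and carries ring B as its only exocyclic carbon, so the flat chromone can take up the aryl group at C2 and the C–C bond formation itself creates the stereocentre under a chiral monovalent rhodium catalyst.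
Ring A is never built, so the dianion acylation and the polyketide folding vanish; O1–C2 is never formed or broken, so no oxa-Michael closure, no racemic background and no enzyme decide the configuration.
The geranyl ether comes in on the boronic acid and meets only neutral or buffered media up to the final fluoride desilylation.

Key step: step 4

Assumption: 5,7-dihydroxy-4H-chromen-4-one is taken as a purchasable catalogue compound; the sense of induction in step 4 is assigned from the 2-cyclohexenone model [(S)-bisphosphine gives (S)-3-arylcyclohexanone, which maps onto 2S here], and the (R)-ligand would be used should the first run show the opposite.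

Geranyl = (2E)-3,7-dimethylocta-2,6-dien-1-yl throughout.

Step 1
Reactants: 1 4-bromophenol; 2 geranyl bromide, (2E)-1-bromo-3,7-dimethylocta-2,6-diene
Product: 3 1-bromo-4-(geranyloxy)benzene
Conditions: K2CO3 (1.5 equiv), acetone, reflux
Reagents that add atoms: none
Why: Williamson ether synthesis, in which the phenoxide displaces the primary allylic bromide by SN2 at C1 of the geranyl unit, so that the (2E) geometry is kept and the aryl bromide is untouched by carbonate.

Step 2
Reactants: 3 1-bromo-4-(geranyloxy)benzene
Product: 6 [4-(geranyloxy)phenyl]boronic acid, via [4-(geranyloxy)phenyl]lithium 4 (not isolated), via lithium triisopropoxy[4-(geranyloxy)phenyl]borate 5 (not isolated)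
Conditions: n-BuLi (1.05 equiv), THF, −78 °C; B(Oi-Pr)3 (1.5 equiv), −78 to 0 °C; cold 0.5 M HCl to pH 5, EtOAc
Reagents that add atoms: triisopropyl borate, CC(C)OB(OC(C)C)OC(C)C; water, O
Why: Bromine–lithium exchange followed by borylation, in which exchange at −78 °C should be far faster than attack of n-BuLi on the allylic ether, the aryllithium is trapped by the borate as the ate complex 5 that cannot take up a second aryl group, and cold hydrolysis at pH 5 frees the boronic acid without ionising the geranyl ether.

Step 3
Reactants: 7 5,7-dihydroxy-4H-chromen-4-one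
Product: 8 5,7-bis(tert-butyldimethylsilyloxy)-4H-chromen-4-one
Conditions: t-BuMe2SiOTf (2.6 equiv), 2,6-lutidine (4 equiv), CH2Cl2, 0 to 25 °C
Reagents that add atoms: tert-butyldimethylsilyl trifluoromethanesulfonate, CC(C)(C)[Si](C)(C)OS(=O)(=O)C(F)(F)F
Why: Silylation of both phenols with the silyl triflate, which is reactive enough for the hydrogen-bonded 5-OH, with 2,6-lutidine as non-nucleophilic base; masking both phenols removes the acidic protons and the 5-hydroxy-4-keto chelate that would otherwise quench or bind the rhodium catalyst of step 4.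

Step 4
Reactants: 8 5,7-bis(tert-butyldimethylsilyloxy)-4H-chromen-4-one; 6 [4-(geranyloxy)phenyl]boronic acid (1.8 equiv)
Product: 9 (2S)-5,7-bis(tert-butyldimethylsilyloxy)-2-[4-(geranyloxy)phenyl]chroman-4-one
Conditions: [Rh(OH)(cod)]2 (2.5 mol %; cod = 1,5-cyclooctadiene), (S)-6,6'-dimethoxy-2,2'-bis[bis(3,4,5-trifluorophenyl)phosphino]-1,1'-biphenyl (5.5 mol %), toluene/H2O (10:1), 25 °C, argon
Reagents that add atoms: none
Why: Hayashi–Miyaura asymmetric 1,4-addition: the Rh–OH complex transmetalates with 6 to an aryl–rhodium species, the C2=C3 bond of 8 coordinates, syn migratory insertion forms the C2–C1' bond and an oxa-π-allyl rhodium enolate, and water protonates C3 and returns Rh–OH. The closest known reaction type is the rhodium/bisphosphine-catalysed addition of arylboronic acids to chromones that carry oxygen at C5 and C7. No ring is closed, since rings A and C are present in 8 and ring B is joined as a whole. The new stereocentre C2 is set in the insertion by the atropisomeric bisphosphine, which leaves one enantioface of the bound enone open; by analogy with 2-cyclohexenone the (S)-ligand should deliver the aryl group so that C2 becomes S. The step needs 1,4- over 1,2-addition and a single arylation without β-aryloxide opening of ring C; the electron-poor phosphine should make rhodium electrophilic enough to insert into the deactivated vinylogous ester at 25 °C, the base-free neutral medium should protonate the enolate before O1 can leave and keeps the aryl silyl ethers intact, and the silyl groups prevent a 5-hydroxy-4-keto chelate from binding rhodium.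

Step 5
Reactants: 9 (2S)-5,7-bis(tert-butyldimethylsilyloxy)-2-[4-(geranyloxy)phenyl]chroman-4-one
Product: 10 (2S)-5,7-dihydroxy-2-[4-(geranyloxy)phenyl]chroman-4-one
Conditions: Bu4NF (2.4 equiv)/AcOH (2.6 equiv), THF, 0 °C; pH 6 phosphate buffer, EtOAc
Reagents that add atoms: none
Why: Fluoride-induced cleavage of the two aryl silyl ethers, driven by the Si–F bond, with acetic acid buffering the liberated phenoxides so that no base is present to open ring C by retro-oxa-Michael elimination at C2, and with the geranyl ether and the stereocentre left untouched.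

**Compound list**
1 | 4-bromophenol | Oc1ccc(Br)cc1 | starting material
2 | geranyl bromide, (2E)-1-bromo-3,7-dimethylocta-2,6-diene | CC(C)=CCC/C(C)=C/CBr | starting material
3 | 1-bromo-4-(geranyloxy)benzene | CC(C)=CCC/C(C)=C/COc1ccc(Br)cc1 | intermediate
4 | [4-(geranyloxy)phenyl]lithium | CC(C)=CCC/C(C)=C/COc1ccc([Li])cc1 | intermediate (not isolated)
5 | lithium triisopropoxy[4-(geranyloxy)phenyl]borate | [Li+].CC(C)=CCC/C(C)=C/COc1ccc([B-](OC(C)C)(OC(C)C)OC(C)C)cc1 | intermediate (not isolated)
6 | [4-(geranyloxy)phenyl]boronic acid | CC(C)=CCC/C(C)=C/COc1ccc(B(O)O)cc1 | intermediate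
7 | 5,7-dihydroxy-4H-chromen-4-one | O=c1ccoc2cc(O)cc(O)c12 | starting material
8 | 5,7-bis(tert-butyldimethylsilyloxy)-4H-chromen-4-one | O=c1ccoc2cc(O[Si](C)(C)C(C)(C)C)cc(O[Si](C)(C)C(C)(C)C)c12 | intermediate
9 | (2S)-5,7-bis(tert-butyldimethylsilyloxy)-2-[4-(geranyloxy)phenyl]chroman-4-one | CC(C)=CCC/C(C)=C/COc1ccc([C@@H]2CC(=O)c3c(O[Si](C)(C)C(C)(C)C)cc(O[Si](C)(C)C(C)(C)C)cc3O2)cc1 | intermediate
10 | (2S)-5,7-dihydroxy-2-[4-(geranyloxy)phenyl]chroman-4-one | CC(C)=CCC/C(C)=C/COc1ccc([C@@H]2CC(=O)c3c(O)cc(O)cc3O2)cc1 | target

Total step count: 5. Longest linear sequence: 4 steps (steps 1, 2, 4, 5).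

**Steps most likely to fail**

Step 4. Insertion of the aryl–rhodium species into the electron-rich vinylogous ester may be slow, so that protodeboronation of 6 outruns addition. The rhodium enolate may also open ring C by β-aryloxide elimination and take up a second aryl group, or the facial selectivity may be poor. The fallback sets out from 3 and 8 and comes back at 9. Compound 3 would be turned with Mg turnings in THF into [4-(geranyloxy)phenyl]magnesium bromide F1. F1 would be added at −78 °C to 8 in the presence of CuBr·SMe2 (10 mol %) and Me3SiCl (2 equiv) to give 5,7-bis(tert-butyldimethylsilyloxy)-2-[4-(geranyloxy)phenyl]-4-(trimethylsilyloxy)-2H-chromene F2. Hydrolysis of the enol ether with aqueous NH4Cl would give racemic 5,7-bis(tert-butyldimethylsilyloxy)-2-[4-(geranyloxy)phenyl]chroman-4-one F3. Preparative chromatography on an amylose tris(3,5-dimethylphenylcarbamate) phase would then separate the enantiomers, and the (2S)-enantiomer is 9.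

Step 3. Silylation of the hydrogen-bonded 5-OH may stay incomplete, and the crowded 5-O-silyl group may be lost on silica or in the aqueous medium of step 4, which would expose a chelating 5-hydroxy-4-ketone. The fallback sets out from 7 and comes back at 10. Ac2O, pyridine and DMAP would give 5,7-diacetoxy-4H-chromen-4-one F4. The rhodium-catalysed arylation of F4 with 6 under the conditions of step 4 would give (2S)-5,7-diacetoxy-2-[4-(geranyloxy)phenyl]chroman-4-one F5. Neutral transesterification (NH4OAc, MeOH/H2O, 25 °C) would then free both phenols and give 10 without fluoride.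

Step 2. n-BuLi may attack the allylic ether (SN2' cleavage, or α-deprotonation and Wittig rearrangement) in competition with the bromine–lithium exchange, and the geranyl group may be lost under acid in the work-up. The fallback sets out from 2 and comes back at 6. Purchased 4-(4,4,5,5-tetramethyl-1,3,2-dioxaborolan-2-yl)phenol F6 would be alkylated with 2 (K2CO3, DMF, 25 °C) to 2-[4-(geranyloxy)phenyl]-4,4,5,5-tetramethyl-1,3,2-dioxaborolane F7. NaIO4 and NH4OAc in acetone/H2O would then cleave the pinacol ester and give 6 with no organolithium step.

**Further compounds**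
F1 | step 4 | [4-(geranyloxy)phenyl]magnesium bromide | CC(C)=CCC/C(C)=C/COc1ccc([Mg]Br)cc1
F2 | step 4 | 5,7-bis(tert-butyldimethylsilyloxy)-2-[4-(geranyloxy)phenyl]-4-(trimethylsilyloxy)-2H-chromene (racemic) | CC(C)=CCC/C(C)=C/COc1ccc(C2C=C(O[Si](C)(C)C)c3c(O[Si](C)(C)C(C)(C)C)cc(O[Si](C)(C)C(C)(C)C)cc3O2)cc1
F3 | step 4 | racemic 5,7-bis(tert-butyldimethylsilyloxy)-2-[4-(geranyloxy)phenyl]chroman-4-one | CC(C)=CCC/C(C)=C/COc1ccc(C2CC(=O)c3c(O[Si](C)(C)C(C)(C)C)cc(O[Si](C)(C)C(C)(C)C)cc3O2)cc1
F4 | step 3 | 5,7-diacetoxy-4H-chromen-4-one | O=c1ccoc2cc(OC(C)=O)cc(OC(C)=O)c12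
F5 | step 3 | (2S)-5,7-diacetoxy-2-[4-(geranyloxy)phenyl]chroman-4-one | CC(C)=CCC/C(C)=C/COc1ccc([C@@H]2CC(=O)c3c(OC(C)=O)cc(OC(C)=O)cc3O2)cc1
F6 | step 2 | 4-(4,4,5,5-tetramethyl-1,3,2-dioxaborolan-2-yl)phenol | CC1(C)OB(OC1(C)C)c1ccc(O)cc1
F7 | step 2 | 2-[4-(geranyloxy)phenyl]-4,4,5,5-tetramethyl-1,3,2-dioxaborolane | CC(C)=CCC/C(C)=C/COc1ccc(B2OC(C)(C)C(C)(C)O2)cc1
A1 | direct plan | methyl (E)-4-(geranyloxy)cinnamate | CC(C)=CCC/C(C)=C/COc1ccc(/C=C/C(=O)OC)cc1
A2 | direct plan | 4-hydroxy-6-[(E)-4-(4-geranyloxyphenyl)-2-oxobut-3-enyl]-2H-pyran-2-one | CC(C)=CCC/C(C)=C/COc1ccc(/C=C/C(=O)Cc2cc(O)cc(=O)o2)cc1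
A3 | direct plan | (E)-2',4',6'-trihydroxy-4-(geranyloxy)chalcone | CC(C)=CCC/C(C)=C/COc1ccc(/C=C/C(=O)c2c(O)cc(O)cc2O)cc1
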